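**Plan** (numbering: chromene O1, C2, C3, C4; side chain on C2 is C1′, C2′, C3′=C4′)
1. Retrosynthesis cuts, in one operation, the side-chain bond C1′–C2′ and the ether bond O1–C2; then C3=C4 of the pyran ring (ring-closing metathesis); in the cyclohexene half, the C3′=C4′ alkene (carboalumination) and the ring–chain bond (Claisen).
2. Enabling feature: C1′, C2 with its methyl, and C3 form an isoprene unit in which C2 is a tertiary allylic ether carbon and C1′ a primary allylic carbon. One (E)-C5 allyl chloride/allyl acetate linchpin can therefore take a carbanion at C1′ and the phenol oxygen at C2. C2′ is allylic to C3′=C4′ and can carry a phenylsulfonyl-stabilised carbanion (the sulfone is a temporary activator, removed in step 12).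
3. Forward: cyclohexene half (steps 1–7), vinylphenol (steps 8–9), then sulfone + linchpin + phenol joined in one flask (step 10), pyran ring closed between C3 and C4 (step 11), sulfone removed, phenol set free.
4. Stereochemistry: the cyclohexene stereocentre comes from a CBS reduction relayed by a suprafacial [3,3] shift; the E alkene from syn-carboalumination; C2 from the chiral Pd catalyst in step 10.

Key step: step 10

Assumption: (2E)-4-chloro-3-methylbut-2-en-1-yl acetate 16 is used as the isomerically pure E compound, since a Z admixture could erode the enantiomeric purity set in step 10.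

**Step 1**
Reactants: 1 2,4,4-trimethylcyclohex-2-en-1-one
Product: 2 (1R)-2,4,4-trimethylcyclohex-2-en-1-ol
Conditions: (S)-Me-CBS (10 mol %), BH3·SMe2 (0.6 equiv), THF, −20 °C; MeOH quench
Reagents that add atoms: none
Why: Corey–Bakshi–Shibata reduction, in which the 2-methyl-substituted alkenyl arm acts as the large group, so the (S)-oxazaborolidine should deliver hydride to the face that gives the (R)-carbinol.

**Step 2**
Reactants: 2 (1R)-2,4,4-trimethylcyclohex-2-en-1-ol
Product: 4 ethyl 2-[(1S)-2,6,6-trimethylcyclohex-2-en-1-yl]acetate, via mixed ketene acetal 3 (not isolated)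
Conditions: MeC(OEt)3 (5 equiv), EtCO2H (cat.), 140 °C, EtOH distilled off
Reagents that add atoms: triethyl orthoacetate, CC(OCC)(OCC)OCC
Why: Johnson–Claisen rearrangement, a suprafacial [3,3] shift that forms the new C–C bond (next to the gem-dimethyl carbon) on the face the C–O bond leaves, so the (R)-carbinol becomes the (S) ring stereocentre and the double bond moves into the 2,3-position.

**Step 3**
Reactants: 4 ethyl 2-[(1S)-2,6,6-trimethylcyclohex-2-en-1-yl]acetate
Product: 5 2-[(1S)-2,6,6-trimethylcyclohex-2-en-1-yl]ethan-1-ol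
Conditions: LiAlH4, Et2O, 0 °C
Reagents that add atoms: none
Why: Hydride reduction of an ester to the primary alcohol, remote from the stereocentre and the ring alkene.

**Step 4**
Reactants: 5 2-[(1S)-2,6,6-trimethylcyclohex-2-en-1-yl]ethan-1-ol
Product: 6 (6S)-6-(2-iodoethyl)-1,5,5-trimethylcyclohex-1-ene
Conditions: I2, PPh3, imidazole, CH2Cl2, 0 °C → rt
Reagents that add atoms: iodine, II
Why: Appel iodination of an unhindered primary alcohol under neutral conditions that leave the trisubstituted alkene in place.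

**Step 5**
Reactants: 6 (6S)-6-(2-iodoethyl)-1,5,5-trimethylcyclohex-1-ene
Product: 7 (6S)-6-(but-3-yn-1-yl)-1,5,5-trimethylcyclohex-1-ene
Conditions: lithium acetylide–ethylenediamine complex, DMSO, rt
Reagents that add atoms: lithium acetylide (as its ethylenediamine complex), [Li]C#C
Why: SN2 alkylation of acetylide by a primary iodide in a dipolar aprotic solvent.

**Step 6**
Reactants: 7 (6S)-6-(but-3-yn-1-yl)-1,5,5-trimethylcyclohex-1-ene
Product: 10 (2E)-3-methyl-5-[(1S)-2,6,6-trimethylcyclohex-2-en-1-yl]pent-2-en-1-ol, via alkenylalane 8 (not isolated), via lithium alkenylalanate 9 (not isolated)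
Conditions: Me3Al (3 equiv), Cp2ZrCl2 (0.25 equiv), CH2Cl2, 0 °C → rt; then n-BuLi, THF, −78 °C; (CH2O)n, → rt
Reagents that add atoms: trimethylaluminium, C[Al](C)C; paraformaldehyde (source of formaldehyde), C=O
Why: Negishi zirconium-catalysed methylalumination adds CH3 and Al syn across the terminal alkyne with Al on the terminal carbon, and the derived alanate is hydroxymethylated with retention, which fixes the E trisubstituted alkene.

**Step 7**
Reactants: 10 (2E)-3-methyl-5-[(1S)-2,6,6-trimethylcyclohex-2-en-1-yl]pent-2-en-1-ol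
Product: 12 (2E)-3-methyl-5-[(1S)-2,6,6-trimethylcyclohex-2-en-1-yl]pent-2-en-1-yl phenyl sulfone, via allylic bromide 11 (not isolated)
Conditions: PBr3, pyridine (cat.), Et2O, −10 °C; crude bromide, PhSO2Na, DMF, rt
Reagents that add atoms: sodium benzenesulfinate, [Na+].[O-]S(=O)c1ccccc1; phosphorus tribromide, BrP(Br)Br (bromine only in 11)
Why: SN2 bromination of a primary allylic alcohol followed by S-alkylation of sulfinate at the primary carbon, a standard route to E prenyl-type sulfones that keeps the alkene geometry.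

**Step 8**
Reactants: 13 2,5-dihydroxybenzaldehyde
Product: 14 2-hydroxy-5-[(triisopropylsilyl)oxy]benzaldehyde
Conditions: TIPSCl (1.05 equiv), imidazole, CH2Cl2, 0 °C
Reagents that add atoms: triisopropylsilyl chloride, CC(C)[Si](Cl)(C(C)C)C(C)C
Why: Silylation should pick the 5-OH because the 2-OH is tied up in a hydrogen bond to the flanking aldehyde.

**Step 9**
Reactants: 14 2-hydroxy-5-[(triisopropylsilyl)oxy]benzaldehyde
Product: 15 2-ethenyl-4-[(triisopropylsilyl)oxy]phenol
Conditions: Ph3PCH3Br (2.3 equiv), KOt-Bu (2.3 equiv), THF, 0 °C → rt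
Reagents that add atoms: methylenetriphenylphosphorane (from methyltriphenylphosphonium bromide), C=P(c1ccccc1)(c1ccccc1)c1ccccc1
Why: Wittig methylenation of a salicylaldehyde with excess ylide, one equivalent of base being used up by the phenol.

**Step 10**
Reactants: 12 (2E)-3-methyl-5-[(1S)-2,6,6-trimethylcyclohex-2-en-1-yl]pent-2-en-1-yl phenyl sulfone; 16 (2E)-4-chloro-3-methylbut-2-en-1-yl acetate; 15 2-ethenyl-4-[(triisopropylsilyl)oxy]phenol
Product: 19 (3S,6E)-3,7-dimethyl-5-(phenylsulfonyl)-9-[(1S)-2,6,6-trimethylcyclohex-2-en-1-yl]nona-1,6-dien-3-yl 2-ethenyl-4-[(triisopropylsilyl)oxy]phenyl ether (both C5 epimers), via lithiated sulfone 17 (not isolated), via sulfone acetate 18 (not isolated)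
Conditions: n-BuLi (1.0 equiv), THF, −78 °C; 16, −78 → −20 °C; then 15, Cs2CO3 (1.2 equiv), Pd2(dba)3·CHCl3 (2.5 mol %), DACH-phenyl Trost ligand (7.5 mol %, enantiomer chosen for the (3S) ether), CH2Cl2 co-solvent, rt
Reagents that add atoms: none
Why: Deprotonation of 12 at C2′ gives the α-sulfonyl allyl anion 17, which displaces chloride from the primary allylic carbon of 16 (SN2, new C1′–C2′ bond, both E alkenes untouched); Pd(0) then ionises the allylic acetate of 18 to a π-allyl complex that the phenoxide of 15 captures at its methyl-bearing terminus to give the tertiary aryl ether. The closest known reaction types are the sulfone-anion/allyl chloride head-to-tail coupling of isoprenoid synthesis (Julia- or Biellmann-type) and the Trost asymmetric allylic etherification of phenols with 3,3-disubstituted allyl esters. No ring is closed in this step. The new stereocentre at C2 is set by the chiral ligand, which differentiates the two faces of the π-allyl terminus; the ligand hand needed could not be derived from a model and is to be fixed by correlation in a first run; the stereocentre at C2′ forms unselectively and is erased in step 12. The step needs α- over γ-alkylation of the allyl anion and SN2 over SN2′ or acyl attack on 16, which the sulfonyl group, the primary chloride and the low temperature should secure. It also needs branched over linear etherification and acetate over sulfinate ionisation, which ligand-directed attack at the more substituted terminus and the much better leaving ability of the allylic acetate at room temperature should secure.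

**Step 11**
Reactants: 19 (3S,6E)-3,7-dimethyl-5-(phenylsulfonyl)-9-[(1S)-2,6,6-trimethylcyclohex-2-en-1-yl]nona-1,6-dien-3-yl 2-ethenyl-4-[(triisopropylsilyl)oxy]phenyl ether
Product: 20 triisopropyl({(2S)-2-methyl-2-[(3E)-4-methyl-2-(phenylsulfonyl)-6-[(1S)-2,6,6-trimethylcyclohex-2-en-1-yl]hex-3-en-1-yl]-2H-chromen-6-yl}oxy)silane (both sulfone epimers)
Conditions: Grubbs II (5 mol %), CH2Cl2 (0.01 M), 40 °C
Reagents that add atoms: none
Why: Ring-closing metathesis of the styrene with the vinyl group on the ether carbon should close the six-membered 2H-pyran ring (C3=C4) with loss of ethylene, the two monosubstituted alkenes reacting far faster than the trisubstituted ones and the quaternary stereocentre staying untouched.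

**Step 12**
Reactants: 20 triisopropyl({(2S)-2-methyl-2-[(3E)-4-methyl-2-(phenylsulfonyl)-6-[(1S)-2,6,6-trimethylcyclohex-2-en-1-yl]hex-3-en-1-yl]-2H-chromen-6-yl}oxy)silane
Product: 21 triisopropyl({(2S)-2-methyl-2-[(3E)-4-methyl-6-[(1S)-2,6,6-trimethylcyclohex-2-en-1-yl]hex-3-en-1-yl]-2H-chromen-6-yl}oxy)silane
Conditions: PdCl2(dppp) (10 mol %), LiBHEt3 (3 equiv), THF, 0 °C
Reagents that add atoms: none
Why: Pd-catalysed reductive desulfonylation of an allylic sulfone, in which hydride goes to the less substituted terminus of the π-allyl intermediate so the trisubstituted alkene keeps its position and E geometry, the 2,2-disubstituted chromene ether being much slower to ionise.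

**Step 13**
Reactants: 21 triisopropyl({(2S)-2-methyl-2-[(3E)-4-methyl-6-[(1S)-2,6,6-trimethylcyclohex-2-en-1-yl]hex-3-en-1-yl]-2H-chromen-6-yl}oxy)silane
Product: 22 (2S)-2-methyl-2-[(3E)-4-methyl-6-[(1S)-2,6,6-trimethylcyclohex-2-en-1-yl]hex-3-en-1-yl]-2H-chromen-6-ol
Conditions: TBAF, AcOH (1 equiv), THF, 0 °C
Reagents that add atoms: none
Why: Fluoride cleavage of the aryl silyl ether should release the phenol without touching the chromene or the alkenes.

**Compound list**
1 | 2,4,4-trimethylcyclohex-2-en-1-one | CC1=CC(C)(C)CCC1=O | starting material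
2 | (1R)-2,4,4-trimethylcyclohex-2-en-1-ol | O[C@H]1C(C)=CC(C)(C)CC1 | intermediate
3 | 1-ethoxyvinyl (1R)-2,4,4-trimethylcyclohex-2-en-1-yl ether (mixed ketene acetal) | C=C(OCC)O[C@H]1C(C)=CC(C)(C)CC1 | intermediate
4 | ethyl 2-[(1S)-2,6,6-trimethylcyclohex-2-en-1-yl]acetate | CC1=CCCC(C)(C)[C@@H]1CC(=O)OCC | intermediate
5 | 2-[(1S)-2,6,6-trimethylcyclohex-2-en-1-yl]ethan-1-ol | CC1=CCCC(C)(C)[C@@H]1CCO | intermediate
6 | (6S)-6-(2-iodoethyl)-1,5,5-trimethylcyclohex-1-ene | CC1=CCCC(C)(C)[C@@H]1CCI | intermediate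
7 | (6S)-6-(but-3-yn-1-yl)-1,5,5-trimethylcyclohex-1-ene | CC1=CCCC(C)(C)[C@@H]1CCC#C | intermediate
8 | dimethyl{(1E)-2-methyl-4-[(1S)-2,6,6-trimethylcyclohex-2-en-1-yl]but-1-en-1-yl}alane | CC1=CCCC(C)(C)[C@@H]1CC/C(C)=C/[Al](C)C | intermediate
9 | lithium butyl(dimethyl){(1E)-2-methyl-4-[(1S)-2,6,6-trimethylcyclohex-2-en-1-yl]but-1-en-1-yl}aluminate | CC1=CCCC(C)(C)[C@@H]1CC/C(C)=C/[Al-](C)(C)CCCC.[Li+] | intermediate
10 | (2E)-3-methyl-5-[(1S)-2,6,6-trimethylcyclohex-2-en-1-yl]pent-2-en-1-ol | CC1=CCCC(C)(C)[C@@H]1CC/C(C)=C/CO | intermediate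
11 | (6S)-6-[(3E)-5-bromo-3-methylpent-3-en-1-yl]-1,5,5-trimethylcyclohex-1-ene | CC1=CCCC(C)(C)[C@@H]1CC/C(C)=C/CBr | intermediate
12 | (2E)-3-methyl-5-[(1S)-2,6,6-trimethylcyclohex-2-en-1-yl]pent-2-en-1-yl phenyl sulfone | CC1=CCCC(C)(C)[C@@H]1CC/C(C)=C/CS(=O)(=O)c1ccccc1 | intermediate
13 | 2,5-dihydroxybenzaldehyde | O=Cc1cc(O)ccc1O | starting material
14 | 2-hydroxy-5-[(triisopropylsilyl)oxy]benzaldehyde | O=Cc1cc(O[Si](C(C)C)(C(C)C)C(C)C)ccc1O | intermediate
15 | 2-ethenyl-4-[(triisopropylsilyl)oxy]phenol | C=Cc1cc(O[Si](C(C)C)(C(C)C)C(C)C)ccc1O | intermediate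
16 | (2E)-4-chloro-3-methylbut-2-en-1-yl acetate | CC(=O)OC/C=C(\C)CCl | starting material
17 | (2E)-1-lithio-3-methyl-5-[(1S)-2,6,6-trimethylcyclohex-2-en-1-yl]pent-2-en-1-yl phenyl sulfone | CC1=CCCC(C)(C)[C@@H]1CC/C(C)=C/C([Li])S(=O)(=O)c1ccccc1 | intermediate
18 | (2E,6E)-3,7-dimethyl-5-(phenylsulfonyl)-9-[(1S)-2,6,6-trimethylcyclohex-2-en-1-yl]nona-2,6-dien-1-yl acetate (both C5 epimers) | CC1=CCCC(C)(C)[C@@H]1CC/C(C)=C/C(S(=O)(=O)c1ccccc1)C/C(C)=C/COC(C)=O | intermediate
19 | (3S,6E)-3,7-dimethyl-5-(phenylsulfonyl)-9-[(1S)-2,6,6-trimethylcyclohex-2-en-1-yl]nona-1,6-dien-3-yl 2-ethenyl-4-[(triisopropylsilyl)oxy]phenyl ether (both C5 epimers) | CC1=CCCC(C)(C)[C@@H]1CC/C(C)=C/C(S(=O)(=O)c1ccccc1)C[C@@](C)(C=C)Oc1ccc(O[Si](C(C)C)(C(C)C)C(C)C)cc1C=C | intermediate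
20 | triisopropyl({(2S)-2-methyl-2-[(3E)-4-methyl-2-(phenylsulfonyl)-6-[(1S)-2,6,6-trimethylcyclohex-2-en-1-yl]hex-3-en-1-yl]-2H-chromen-6-yl}oxy)silane (both sulfone epimers) | CC1=CCCC(C)(C)[C@@H]1CC/C(C)=C/C(S(=O)(=O)c1ccccc1)C[C@@]1(C)C=Cc2cc(O[Si](C(C)C)(C(C)C)C(C)C)ccc2O1 | intermediate
21 | triisopropyl({(2S)-2-methyl-2-[(3E)-4-methyl-6-[(1S)-2,6,6-trimethylcyclohex-2-en-1-yl]hex-3-en-1-yl]-2H-chromen-6-yl}oxy)silane | CC1=CCCC(C)(C)[C@@H]1CC/C(C)=C/CC[C@@]1(C)C=Cc2cc(O[Si](C(C)C)(C(C)C)C(C)C)ccc2O1 | intermediate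
22 | (2S)-2-methyl-2-[(3E)-4-methyl-6-[(1S)-2,6,6-trimethylcyclohex-2-en-1-yl]hex-3-en-1-yl]-2H-chromen-6-ol | CC1=CCCC(C)(C)[C@@H]1CC/C(C)=C/CC[C@@]1(C)C=Cc2cc(O)ccc2O1 | target

**Totals:** 13 steps; longest linear sequence 11 steps (steps 1–7, then 10–13).

**Steps most likely to fail**

1. Step 10. What may go wrong: loss of regio- or enantiocontrol in the etherification (phenoxide attack at the primary allyl terminus, re-ionisation of the tertiary ether, an unselective background path), or acyl transfer from the acetate to the sulfonyl carbanion in the first stage. Fallback, from 15 and 12, back at 19: the ether stereocentre is made first and the C–C bond last. Phenol 15 is O-alkylated with racemic 2-methyl-2-vinyloxirane F1 (Pd2(dba)3·CHCl3, Trost ligand, CH2Cl2, rt; dynamic kinetic asymmetric opening, the alkoxide of the π-allyl intermediate steering the phenol to the methyl-bearing carbon) to give (2R)-2-{2-ethenyl-4-[(triisopropylsilyl)oxy]phenoxy}-2-methylbut-3-en-1-ol F2. Tf2O and 2,6-lutidine at −78 °C convert it into (2R)-2-{2-ethenyl-4-[(triisopropylsilyl)oxy]phenoxy}-2-methylbut-3-en-1-yl trifluoromethanesulfonate F3, which cannot eliminate because the neighbouring carbon bears no hydrogen. The lithiated sulfone 17 (from 12, n-BuLi, THF/DMPU, −78 °C) displaces the triflate and gives 19.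

2. Step 12. What may go wrong: hydride delivery to the wrong allyl terminus, or Pd(0) insertion into the allylic C2–O1 bond of the pyran with reductive ring opening. Fallback, from 19, back at 21: the sulfone is removed before the pyran ring exists, by electron transfer instead of Pd hydride (6 % Na(Hg), Na2HPO4, MeOH/THF, −20 °C). This gives (3S,6E)-3,7-dimethyl-9-[(1S)-2,6,6-trimethylcyclohex-2-en-1-yl]nona-1,6-dien-3-yl 2-ethenyl-4-[(triisopropylsilyl)oxy]phenyl ether F4, which is closed with the Ru catalyst of step 11 to 21.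

3. Step 2. What may go wrong: slow [3,3] shift at the carbon next to the quaternary centre, with competing acid-catalysed dehydration of the allylic alcohol. Fallback, from 1, back at 5: the ring–chain bond is made by copper-mediated anti-SN2′ substitution. Compound 1 is reduced with the (R)-CBS catalyst to (1S)-2,4,4-trimethylcyclohex-2-en-1-ol F5, which is esterified (picolinic acid, DCC, DMAP) to (1S)-2,4,4-trimethylcyclohex-2-en-1-yl pyridine-2-carboxylate F6. Vinylmagnesium bromide with CuBr·SMe2 substitutes it anti to the leaving group to give (6S)-6-ethenyl-1,5,5-trimethylcyclohex-1-ene F7. 9-BBN, then NaOH/H2O2, hydroborates only the vinyl group and gives 5.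

**Further compounds**
F1 | step 10 | 2-methyl-2-vinyloxirane (racemic) | CC1(C=C)CO1
F2 | step 10 | (2R)-2-{2-ethenyl-4-[(triisopropylsilyl)oxy]phenoxy}-2-methylbut-3-en-1-ol | OC[C@@](C)(C=C)Oc1ccc(O[Si](C(C)C)(C(C)C)C(C)C)cc1C=C
F3 | step 10 | (2R)-2-{2-ethenyl-4-[(triisopropylsilyl)oxy]phenoxy}-2-methylbut-3-en-1-yl trifluoromethanesulfonate | O=S(=O)(OC[C@@](C)(C=C)Oc1ccc(O[Si](C(C)C)(C(C)C)C(C)C)cc1C=C)C(F)(F)F
F4 | step 12 | (3S,6E)-3,7-dimethyl-9-[(1S)-2,6,6-trimethylcyclohex-2-en-1-yl]nona-1,6-dien-3-yl 2-ethenyl-4-[(triisopropylsilyl)oxy]phenyl ether | CC1=CCCC(C)(C)[C@@H]1CC/C(C)=C/CC[C@@](C)(C=C)Oc1ccc(O[Si](C(C)C)(C(C)C)C(C)C)cc1C=C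
F5 | step 2 | (1S)-2,4,4-trimethylcyclohex-2-en-1-ol | O[C@@H]1C(C)=CC(C)(C)CC1
F6 | step 2 | (1S)-2,4,4-trimethylcyclohex-2-en-1-yl pyridine-2-carboxylate | O=C(O[C@@H]1C(C)=CC(C)(C)CC1)c1ccccn1
F7 | step 2 | (6S)-6-ethenyl-1,5,5-trimethylcyclohex-1-ene | CC1=CCCC(C)(C)[C@@H]1C=C
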